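The route rests on taking the four contiguous oxygen-bearing carbons of benzene ring A (C6, C7, C8 and C8a, with O–C6 para to O–C8a) intact from dimethyl squarate and closing the ring across C4a–C8a. The precursor is a squarate-derived 4-methoxycyclobutenone carrying an (E)-3,3-diethoxypropenyl group on its quaternary carbon. On thermolysis it passes through a dienylketene that ring-closes and tautomerizes, giving in one operation a fully oxygenated phenol with C5–H, C4a and the masked formyl carbon (future C4) in place. Selective cleavage of the C7 methyl ether, which alone sits para to the freed aldehyde, and a Perkin–Oglialoro condensation with 6,7-dihydroxycoumarin-3-acetic acid then build pyranone ring B next to the C3–C3′ bond.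

Key step: step 3

Remark: coumarin locants are used, unprimed for the 7-hydroxy-6,8-dimethoxy half (benzene ring A, pyranone ring B) and primed for the 6,7-dihydroxy half (pyranone ring C, benzene ring D); the target is achiral, and the only stereocentre of the route (the quaternary ring carbon of the cyclobutenone, racemic) is destroyed in the key step.

Remark: the C7 oxygen is taken through the ring-forming step as a methyl ether, so that the cyclobutenone is reached from dimethyl squarate by organolithium addition and O-methylation alone; it is freed at the salicylaldehyde stage (step 5), where it is the only methoxy group para to the formyl group.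

Step 1
Reactants: 1 (3,3-diethoxyprop-1-yne)
Product: 2 tributyl[(E)-3,3-diethoxyprop-1-en-1-yl]stannane
Conditions: Bu3SnH, AIBN (cat.), neat, 90 °C
Reagents that add atoms: tributyltin hydride (Bu3SnH), CCCC[SnH](CCCC)CCCC
Why: Radical hydrostannylation of a terminal alkyne puts tin on the terminal carbon and, because stannyl radical addition is reversible, funnels the product to the E vinylstannane; any Z isomer carried on is harmless because this alkene carbon becomes aromatic C4a.

Step 2
Reactants: 2 (the vinylstannane), 3 (dimethyl squarate)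
Product: 6 racemic 4-[(E)-3,3-diethoxyprop-1-en-1-yl]-2,3,4-trimethoxycyclobut-2-en-1-one, via alkenyllithium 4 (not isolated), via lithium alkoxide 5 (not isolated)
Conditions: n-BuLi, THF, −78 °C; then 3, THF, −78 °C; then MeOTf, −78 to 0 °C
Reagents that add atoms: methyl trifluoromethanesulfonate (MeOTf), COS(=O)(=O)C(F)(F)F
Why: Tin–lithium exchange proceeds with retention of alkene geometry, the alkenyllithium adds 1,2 to one of the two equivalent carbonyl groups of the squaric ester, and the tertiary lithium alkoxide is O-methylated in situ by methyl triflate (the standard entry to 4-alkenyl-4-methoxycyclobutenones); the new stereocentre C4 forms as a racemate, which is of no consequence because step 3 destroys it.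

Step 3
Reactants: 6 (the cyclobutenone)
Product: 9 phenol 6-(diethoxymethyl)-2,3,4-trimethoxyphenol, via dienylketene 7 (not isolated), via cyclohexadienone 8 (not isolated)
Conditions: p-xylene (dilute, degassed), 138 °C
Reagents that add atoms: none
Why: On heating, the C1–C4 bond of 6 breaks in a conrotatory 4π ring opening to dienylketene 7, in which the C4 methoxy donor has rotated outward and the alkenyl group therefore lies cis to the ketene. Disrotatory 6π electrocyclization of this triene bonds the ketene carbon (future C8a) to the alkene terminus (future C4a) and closes carbocyclic ring A as cyclohexa-2,4-dienone 8, which enolizes irreversibly to phenol 9. The closest known reaction type is the thermal ring expansion of squarate-derived 4-alkenyl-4-alkoxy (or 4-hydroxy) cyclobutenones to hydroquinone monoethers. No stereocentre survives, since C4 of 6 becomes sp2 on ring opening and the sp3 carbon of 8 is lost on tautomerization. The step needs torquoselectivity, secured by the outward preference of the oxygen donor at C4, and a fixed oxygen sequence, secured by ring connectivity (carbonyl carbon to C8a, C2 to C8, C3 to C7, C4 to C6); the neutral conditions leave the diethyl acetal untouched.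

Step 4
Reactants: 9 (the phenol acetal)
Product: 10 salicylaldehyde 2-hydroxy-3,4,5-trimethoxybenzaldehyde
Conditions: 1 M HCl, THF, rt
Reagents that add atoms: water, O
Why: Acid-catalysed hydrolysis of an aryl-stabilised diethyl acetal is fast at room temperature and leaves the aryl methyl ethers and the phenol untouched.

Step 5
Reactants: 10 (2-hydroxy-3,4,5-trimethoxybenzaldehyde)
Product: 11 salicylaldehyde 2,4-dihydroxy-3,5-dimethoxybenzaldehyde
Conditions: LiCl, DMF, 150 °C; then 1 M HCl
Reagents that add atoms: none
Why: Chloride in hot DMF dealkylates aryl methyl ethers by SN2 attack on the methyl group only when the departing phenoxide is conjugated with an acceptor, and the C4 methoxy group (future C7–O) is the only one para to the hydrogen-bond-activated formyl group, while the C3 and C5 methoxy groups are meta to it (regioselective nucleophilic demethylation of an activated aryl methyl ether).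

Step 6
Reactants: 12 (2,4,5-trihydroxybenzaldehyde), 13 (succinic anhydride)
Product: 15 acid 2-(6,7-dihydroxy-2-oxo-2H-chromen-3-yl)acetic acid, via bis(hemisuccinate) 14 (not isolated)
Conditions: 13 (excess), disodium succinate (Na2C4H4O4), melt, 150 °C, N2; then 3 M HCl, reflux
Reagents that add atoms: none
Why: Perkin condensation with succinic anhydride: the phenols are succinoylated in the melt, the hemisuccinate ester on the oxygen ortho to the formyl group undergoes intramolecular aldol condensation and dehydration to close pyranone ring C with the CH2CO2H group at C3′, and hot aqueous acid then cleaves the two remaining aryl hemisuccinates of 14.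

Step 7
Reactants: 11 (2,4-dihydroxy-3,5-dimethoxybenzaldehyde), 15 (the coumarin-3-acetic acid)
Product: 17 triacetate 3-[6,7-bis(acetyloxy)-2-oxo-2H-chromen-3-yl]-6,8-dimethoxy-2-oxo-2H-chromen-7-yl acetate, via aryl ester 16 (not isolated)
Conditions: Ac2O, Et3N, 110 °C
Reagents that add atoms: acetic anhydride, CC(=O)OC(C)=O
Why: Perkin–Oglialoro condensation: acetic anhydride acetylates the free hydroxyl groups and activates the acid as a mixed anhydride, the salicylaldehyde oxygen is acylated to give 16, and base-mediated intramolecular Knoevenagel-type condensation of the CH2 group (activated by the ester and the adjacent coumarin double bond, hence far more acidic than an acetyl CH3) with the formyl group closes pyranone ring B.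

Step 8
Reactants: 17 (the triacetate)
Product: 18 arteminorin C, 7-hydroxy-3-(6,7-dihydroxy-2-oxo-2H-chromen-3-yl)-6,8-dimethoxy-2H-chromen-2-one
Conditions: 3 M HCl, MeOH/THF, 60 °C, Ar
Reagents that add atoms: none
Why: Acid-catalysed methanolysis (transesterification) removes the three aryl acetates, while the aryl methyl ethers and both lactones are stable to methanolic HCl and the acidic medium protects the catechol from air oxidation.

Compound list
1 | 3,3-diethoxyprop-1-yne | C#CC(OCC)OCC | starting material
2 | tributyl[(E)-3,3-diethoxyprop-1-en-1-yl]stannane | CCCC[Sn](CCCC)(CCCC)/C=C/C(OCC)OCC | intermediate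
3 | dimethyl squarate (3,4-dimethoxycyclobut-3-ene-1,2-dione) | COC1=C(OC)C(=O)C1=O | starting material
4 | [(E)-3,3-diethoxyprop-1-en-1-yl]lithium (not isolated) | [Li]/C=C/C(OCC)OCC | intermediate
5 | racemic lithium 1-[(E)-3,3-diethoxyprop-1-en-1-yl]-2,3-dimethoxy-4-oxocyclobut-2-en-1-olate (not isolated) | [Li+].[O-]C1(/C=C/C(OCC)OCC)C(OC)=C(OC)C1=O | intermediate
6 | racemic 4-[(E)-3,3-diethoxyprop-1-en-1-yl]-2,3,4-trimethoxycyclobut-2-en-1-one | O=C1C(OC)=C(OC)C1(OC)/C=C/C(OCC)OCC | intermediate
7 | (3Z,5E)-7,7-diethoxy-2,3,4-trimethoxyhepta-1,3,5-trien-1-one (not isolated) | O=C=C(OC)/C(OC)=C(OC)\C=C\C(OCC)OCC | intermediate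
8 | racemic 6-(diethoxymethyl)-2,3,4-trimethoxycyclohexa-2,4-dien-1-one (not isolated) | O=C1C(OC)=C(OC)C(OC)=CC1C(OCC)OCC | intermediate
9 | 6-(diethoxymethyl)-2,3,4-trimethoxyphenol | CCOC(OCC)c1cc(OC)c(OC)c(OC)c1O | intermediate
10 | 2-hydroxy-3,4,5-trimethoxybenzaldehyde | O=Cc1cc(OC)c(OC)c(OC)c1O | intermediate
11 | 2,4-dihydroxy-3,5-dimethoxybenzaldehyde | O=Cc1cc(OC)c(O)c(OC)c1O | intermediate
12 | 2,4,5-trihydroxybenzaldehyde | O=Cc1cc(O)c(O)cc1O | starting material
13 | succinic anhydride | O=C1CCC(=O)O1 | starting material
14 | 4,4'-{[3-(carboxymethyl)-2-oxo-2H-chromene-6,7-diyl]bis(oxy)}bis(4-oxobutanoic acid) (not isolated) | OC(=O)CCC(=O)Oc1cc2cc(CC(O)=O)c(=O)oc2cc1OC(=O)CCC(O)=O | intermediate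
15 | 2-(6,7-dihydroxy-2-oxo-2H-chromen-3-yl)acetic acid | OC(=O)Cc1cc2cc(O)c(O)cc2oc1=O | intermediate
16 | 3-(acetyloxy)-6-formyl-2,4-dimethoxyphenyl 2-[6,7-bis(acetyloxy)-2-oxo-2H-chromen-3-yl]acetate (not isolated) | CC(=O)Oc1c(OC)cc(C=O)c(OC(=O)Cc2cc3cc(OC(C)=O)c(OC(C)=O)cc3oc2=O)c1OC | intermediate
17 | 3-[6,7-bis(acetyloxy)-2-oxo-2H-chromen-3-yl]-6,8-dimethoxy-2-oxo-2H-chromen-7-yl acetate | COc1cc2cc(-c3cc4cc(OC(C)=O)c(OC(C)=O)cc4oc3=O)c(=O)oc2c(OC)c1OC(C)=O | intermediate
18 | arteminorin C, 7-hydroxy-3-(6,7-dihydroxy-2-oxo-2H-chromen-3-yl)-6,8-dimethoxy-2H-chromen-2-one | COc1cc2cc(-c3cc4cc(O)c(O)cc4oc3=O)c(=O)oc2c(OC)c1O | target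

Total step count: 8. Longest linear sequence: 7 steps (steps 1, 2, 3, 4, 5, 7, 8); step 6 runs in parallel.

Steps most likely to fail

Step 3. The dienylketene may be consumed by intermolecular reactions (addition of phenol already formed, or ketene dimerization) before it cyclizes, or the allylic acetal may ionize at the temperature needed for ring opening. The fallback changes the ring-closing event; it sets out from 1 and 3 and comes back to the route at 10. Deprotonation of alkyne 1 with n-BuLi (THF, −78 °C) should give (3,3-diethoxyprop-1-yn-1-yl)lithium F1 in the flask, and its addition to 3 should give racemic lithium 1-(3,3-diethoxyprop-1-yn-1-yl)-2,3-dimethoxy-4-oxocyclobut-2-en-1-olate F2 which, on NH4Cl quench, is protonated to racemic 4-(3,3-diethoxyprop-1-yn-1-yl)-4-hydroxy-2,3-dimethoxycyclobut-2-en-1-one F3 for isolation. Heating F3 in p-xylene should give, by the known ring expansion of 4-alkynyl-4-hydroxycyclobutenones through an enynylketene and a diradical, 5-(diethoxymethyl)-2,3-dimethoxycyclohexa-2,5-diene-1,4-dione F4 as the quinone. Reduction of F4 with Na2S2O4 (THF/water) should give 2-(diethoxymethyl)-5,6-dimethoxybenzene-1,4-diol F5 and dilute HCl in the same flask should convert F5 into 2,5-dihydroxy-3,4-dimethoxybenzaldehyde F6 with loss of ethanol. MeI (one equivalent) and K2CO3 in acetone should then methylate only the 5-hydroxyl of F6, the 2-hydroxyl being held in a hydrogen bond to the formyl group, to give 10.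

Step 5. Chloride may attack more than one methyl group, the reaction may stall once the phenoxide formed deactivates the ring, or the hot salicylaldehyde may degrade. The fallback differentiates the C7 oxygen as a benzyl ether before the arene exists; it sets out from 3, uses alkenyllithium 4 generated as in step 2, and comes back at 11. Alkoxide-catalysed alkoxy exchange (addition–elimination) of 3 with one equivalent of benzyl alcohol (NaH cat., THF, 0 °C) should give, after chromatographic removal of unchanged 3 and of doubly exchanged material, 3-(benzyloxy)-4-methoxycyclobut-3-ene-1,2-dione F7 as the mixed ester. Addition of 4 to F7 is expected to take place at both carbonyl groups without useful selectivity and to give racemic lithium 2-(benzyloxy)-1-[(E)-3,3-diethoxyprop-1-en-1-yl]-3-methoxy-4-oxocyclobut-2-en-1-olate F8 together with its regioisomer racemic lithium 3-(benzyloxy)-1-[(E)-3,3-diethoxyprop-1-en-1-yl]-2-methoxy-4-oxocyclobut-2-en-1-olate F9 in the same flask. Methylation with MeOTf should convert F8 into racemic 3-(benzyloxy)-4-[(E)-3,3-diethoxyprop-1-en-1-yl]-2,4-dimethoxycyclobut-2-en-1-one F10 and F9 into racemic 2-(benzyloxy)-4-[(E)-3,3-diethoxyprop-1-en-1-yl]-3,4-dimethoxycyclobut-2-en-1-one F11 which is removed by chromatography. Thermolysis of F10 as in step 3 should give 3-(benzyloxy)-6-(diethoxymethyl)-2,4-dimethoxyphenol F12 and hydrolysis as in step 4 should turn F12 into 4-(benzyloxy)-2-hydroxy-3,5-dimethoxybenzaldehyde F13 with loss of ethanol. Hydrogenolysis of F13 (H2, Pd/C, EtOAc, rt) should give 11 and toluene.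

Step 6. The acid formed may condense a second time with aldehyde to give a symmetrical bicoumarin, and the unprotected polyphenol may oligomerize or degrade in the hot melt. The fallback replaces the Perkin condensation by Wittig olefination and thermal lactonization; it sets out from 12 and comes back at 15. Aldehyde 12 is heated with diethyl 2-(triphenyl-λ5-phosphanylidene)butanedioate in N,N-diethylaniline at reflux. Olefination should give diethyl (E)-2-[(2,4,5-trihydroxyphenyl)methylidene]butanedioate F14 as a transient intermediate, and F14 should isomerize and lactonize in the hot amine, with loss of ethanol, to ethyl 2-(6,7-dihydroxy-2-oxo-2H-chromen-3-yl)acetate F15 in the same pot. Hydrolysis of F15 (aq. HCl/AcOH, reflux) should give 15.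

Further compounds
F1 | step 3 | (3,3-diethoxyprop-1-yn-1-yl)lithium | [Li]C#CC(OCC)OCC
F2 | step 3 | racemic lithium 1-(3,3-diethoxyprop-1-yn-1-yl)-2,3-dimethoxy-4-oxocyclobut-2-en-1-olate | [Li+].[O-]C1(C#CC(OCC)OCC)C(OC)=C(OC)C1=O
F3 | step 3 | racemic 4-(3,3-diethoxyprop-1-yn-1-yl)-4-hydroxy-2,3-dimethoxycyclobut-2-en-1-one | O=C1C(OC)=C(OC)C1(O)C#CC(OCC)OCC
F4 | step 3 | 5-(diethoxymethyl)-2,3-dimethoxycyclohexa-2,5-diene-1,4-dione | CCOC(OCC)C1=CC(=O)C(OC)=C(OC)C1=O
F5 | step 3 | 2-(diethoxymethyl)-5,6-dimethoxybenzene-1,4-diol | CCOC(OCC)c1cc(O)c(OC)c(OC)c1O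
F6 | step 3 | 2,5-dihydroxy-3,4-dimethoxybenzaldehyde | O=Cc1cc(O)c(OC)c(OC)c1O
F7 | step 5 | 3-(benzyloxy)-4-methoxycyclobut-3-ene-1,2-dione | COC1=C(OCc2ccccc2)C(=O)C1=O
F8 | step 5 | racemic lithium 2-(benzyloxy)-1-[(E)-3,3-diethoxyprop-1-en-1-yl]-3-methoxy-4-oxocyclobut-2-en-1-olate | [Li+].[O-]C1(/C=C/C(OCC)OCC)C(OCc2ccccc2)=C(OC)C1=O
F9 | step 5 | racemic lithium 3-(benzyloxy)-1-[(E)-3,3-diethoxyprop-1-en-1-yl]-2-methoxy-4-oxocyclobut-2-en-1-olate | [Li+].[O-]C1(/C=C/C(OCC)OCC)C(OC)=C(OCc2ccccc2)C1=O
F10 | step 5 | racemic 3-(benzyloxy)-4-[(E)-3,3-diethoxyprop-1-en-1-yl]-2,4-dimethoxycyclobut-2-en-1-one | O=C1C(OC)=C(OCc2ccccc2)C1(OC)/C=C/C(OCC)OCC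
F11 | step 5 | racemic 2-(benzyloxy)-4-[(E)-3,3-diethoxyprop-1-en-1-yl]-3,4-dimethoxycyclobut-2-en-1-one | O=C1C(OCc2ccccc2)=C(OC)C1(OC)/C=C/C(OCC)OCC
F12 | step 5 | 3-(benzyloxy)-6-(diethoxymethyl)-2,4-dimethoxyphenol | CCOC(OCC)c1cc(OC)c(OCc2ccccc2)c(OC)c1O
F13 | step 5 | 4-(benzyloxy)-2-hydroxy-3,5-dimethoxybenzaldehyde | O=Cc1cc(OC)c(OCc2ccccc2)c(OC)c1O
F14 | step 6 | diethyl (E)-2-[(2,4,5-trihydroxyphenyl)methylidene]butanedioate | CCOC(=O)C/C(=C\c1cc(O)c(O)cc1O)C(=O)OCC
F15 | step 6 | ethyl 2-(6,7-dihydroxy-2-oxo-2H-chromen-3-yl)acetate | CCOC(=O)Cc1cc2cc(O)c(O)cc2oc1=O
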